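**Retrosynthetic overview**

- Ring A of the target has C4a flanked by the oxygen-bearing carbons C5 and C8a and carrying the acyl carbon C4. This is the pattern of 2-acetylcyclohexane-1,3-dione (1), so the carbocycle is bought saturated and the acetyl CH3 becomes C3.
- 1 is silylated twice (2, then bis-silyl dienol ether 3). C2–C3 is cut back to 3 and hexadecanal (4) by an asymmetric Mukaiyama aldol that sets C2; O1–C8a is cut back to an acid cyclodehydration of the aldol (5, 6) that gives bicyclic dione 7.
- Late stage: ring A is aromatized through C8 bromide 8 to phenol 9. The C8 oxygen comes from para-oxidation to quinone 10 and reduction to target 11.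
- Ring order: carbocycle present from 1, ring B closed in step 3, ring A made aromatic in step 4.

Key step: step 3

Assumption: the titanium–BINOL catalyst is taken to keep its usual facial sense, so that the (S)-ligand sends the nucleophile to the Si face of hexadecanal and gives (R) at C2; if the sense proves opposite with this diene, (R)-BINOL is used instead.

**Route**

Step 1
Reactants: 1 2-acetylcyclohexane-1,3-dione
Product: 2 2-acetyl-3-(trimethylsilyloxy)cyclohex-2-en-1-one
Conditions: TMSCl, Et3N, Et2O, 0 °C → rt; filtered under Ar, used crude
Reagents that add atoms: chlorotrimethylsilane, C[Si](C)(C)Cl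
Why: The triketone is a strongly acidic enol, so TMSCl/Et3N should silylate the enol oxygen cleanly (O-silylation of a β-dicarbonyl enol, first stage of a Chan-type diene preparation); the O-silyl isomers interconvert by silyl shift and lead to the same dienolate in step 2.

Step 2
Reactants: 2 2-acetyl-3-(trimethylsilyloxy)cyclohex-2-en-1-one
Product: 3 3-(trimethylsilyloxy)-2-[1-(trimethylsilyloxy)ethenyl]cyclohex-2-en-1-one
Conditions: LiN(iPr)2 (LDA), THF, −78 °C; then TMSCl, −78 → 0 °C; non-aqueous work-up, used crude
Reagents that add atoms: chlorotrimethylsilane, C[Si](C)(C)Cl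
Why: Kinetic deprotonation by LDA should take the acetyl CH3 (methyl before methylene, as in β-dicarbonyl dianion chemistry, and the acetyl group, twisted out of the enone plane, is the more ketone-like carbonyl, whereas the ring C6 hydrogens belong to a vinylogous silyl ester), and O-silylation of the enolate gives the bis-silyl dienol ether, the standard second stage of 1,3-bis(silyloxy)diene synthesis.

Step 3
Reactants: 3 3-(trimethylsilyloxy)-2-[1-(trimethylsilyloxy)ethenyl]cyclohex-2-en-1-one; 4 hexadecanal
Product: 7 (R)-2-pentadecyl-2,3,7,8-tetrahydro-4H-chromene-4,5(6H)-dione, via bis-silyl aldol adduct 5 (not isolated), via hydroxy triketone 6 (not isolated)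
Conditions: Ti(OiPr)4 (20 mol %), (S)-BINOL (20 mol %), 4 Å MS, THF, −78 °C → rt; then TFA, CH2Cl2, 0 °C → rt
Reagents that add atoms: none
Why: The titanium–BINOL complex binds hexadecanal and the terminal CH2 of the silyl enol ether of 3 attacks it through an open transition state (Mukaiyama aldol of a Chan-type bis-silyl diene), forming C2–C3 and, after silyl transfer, 5. The closest known reaction is the Ti(OiPr)4/BINOL-catalysed aldol of 1,3-bis(silyloxy)dienes from β-keto esters and β-diketones with aldehydes, whose diketone adducts close to 2,3-dihydro-4H-pyran-4-ones on acid treatment; the acyl group on the central diene carbon is the new element here. TFA strips both silyl groups to give 6, whose C2 hydroxyl adds to the protonated ring carbonyl C8a (6-exo-trig) and water is then lost, closing ring B through O1–C8a as a vinylogous ester. C2 is set by the catalyst alone (Si-face attack under the (S)-ligand) and keeps its configuration because the C2–O bond is never broken. Site selectivity is secured by the substrate: only the unsubstituted enol ether terminus is nucleophilic and open, and the two ring carbonyls of 6 are equivalent, so closure on either gives 7. The acid stage is kept cold and short so that the aldol does not eliminate to the enone, whose oxa-Michael closure would give racemic 7.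

Step 4
Reactants: 7 (R)-2-pentadecyl-2,3,7,8-tetrahydro-4H-chromene-4,5(6H)-dione
Product: 9 (R)-5-hydroxy-2-pentadecylchroman-4-one, via C8 bromide 8 (not isolated)
Conditions: NBS (1.0 equiv), AIBN (cat.), PhCF3, 80 °C; then Et3N, 0 °C → rt
Reagents that add atoms: none
Why: Wohl–Ziegler bromination should pick the weakest C–H bond, the allylic C8–H next to the C4a=C8a double bond (the radical is delocalized to C4a between two carbonyls), rather than C3–H or C2–H, so that loss of HBr across C7–C8 and enolization of the resulting dienone deliver the phenol without touching C2–C3 or the C2 stereocenter.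

Step 5
Reactants: 9 (R)-5-hydroxy-2-pentadecylchroman-4-one
Product: 10 (R)-2-pentadecyl-2,3-dihydro-4H-chromene-4,5,8-trione
Conditions: (KSO3)2NO (2.5 equiv), KH2PO4 (aq.), Bu4NHSO4 (cat.), CH2Cl2/H2O, rt
Reagents that add atoms: potassium nitrosodisulfonate (Fremy's salt), [K+].[K+].[O-]S(=O)(=O)N([O])S(=O)(=O)[O-]
Why: In this Teuber oxidation the nitroxyl radical takes the phenolic hydrogen and a second equivalent adds at the free para position C8 and loses imidodisulfonate to give the para-quinone, as known for peri-hydroxy aryl ketones with a free para position, and the buffered near-neutral two-phase medium should keep C3 from enolizing, so C2 is safe.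

Step 6
Reactants: 10 (R)-2-pentadecyl-2,3-dihydro-4H-chromene-4,5,8-trione
Product: 11 (R)-5,8-dihydroxy-2-pentadecylchroman-4-one
Conditions: Na2S2O4 (aq.), EtOAc, rt, Ar; crude 10 used at once
Reagents that add atoms: none
Why: Dithionite reduces the quinone to the hydroquinone by two-electron transfer at near-neutral pH (standard quinone reduction), which leaves the C4 ketone and the C2 stereocenter untouched.

**Compound list**

1 | 2-acetylcyclohexane-1,3-dione | CC(=O)C1C(=O)CCCC1=O | starting material
2 | 2-acetyl-3-(trimethylsilyloxy)cyclohex-2-en-1-one | CC(=O)C1=C(O[Si](C)(C)C)CCCC1=O | intermediate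
3 | 3-(trimethylsilyloxy)-2-[1-(trimethylsilyloxy)ethenyl]cyclohex-2-en-1-one | C=C(O[Si](C)(C)C)C1=C(O[Si](C)(C)C)CCCC1=O | intermediate
4 | hexadecanal | CCCCCCCCCCCCCCCC=O | starting material
5 | 3-(trimethylsilyloxy)-2-[(3R)-3-(trimethylsilyloxy)octadecanoyl]cyclohex-2-en-1-one | CCCCCCCCCCCCCCC[C@@H](O[Si](C)(C)C)CC(=O)C1=C(O[Si](C)(C)C)CCCC1=O | intermediate (not isolated)
6 | 3-hydroxy-2-[(3R)-3-hydroxyoctadecanoyl]cyclohex-2-en-1-one | CCCCCCCCCCCCCCC[C@@H](O)CC(=O)C1=C(O)CCCC1=O | intermediate (not isolated)
7 | (R)-2-pentadecyl-2,3,7,8-tetrahydro-4H-chromene-4,5(6H)-dione | CCCCCCCCCCCCCCC[C@@H]1CC(=O)C2=C(CCCC2=O)O1 | intermediate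
8 | (2R)-8-bromo-2-pentadecyl-2,3,7,8-tetrahydro-4H-chromene-4,5(6H)-dione, both C8 epimers | CCCCCCCCCCCCCCC[C@@H]1CC(=O)C2=C(C(Br)CCC2=O)O1 | intermediate (not isolated)
9 | (R)-5-hydroxy-2-pentadecylchroman-4-one | CCCCCCCCCCCCCCC[C@@H]1CC(=O)c2c(O)cccc2O1 | intermediate
10 | (R)-2-pentadecyl-2,3-dihydro-4H-chromene-4,5,8-trione | CCCCCCCCCCCCCCC[C@@H]1CC(=O)C2=C(O1)C(=O)C=CC2=O | intermediate
11 | (R)-5,8-dihydroxy-2-pentadecylchroman-4-one | CCCCCCCCCCCCCCC[C@@H]1CC(=O)c2c(O)ccc(O)c2O1 | target

**Step count**

Total steps: 6. Longest linear sequence: 6 steps (1 to 11); hexadecanal 4 joins at step 3.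

**Steps most likely to fail**

1. Step 3. The tricarbonyl product may bind titanium and stall turnover, the acyl-substituted diene may react with poor facial selectivity, or the aldol may eliminate during the acid stage and reclose without selectivity. Wrong-site enolization in step 2 would also show up here. The fallback sets out from hexadecanal 4, uses known reactions only and needs no dienol ether. Roskamp homologation (ethyl diazoacetate, SnCl2 cat., CH2Cl2) should give ethyl 3-oxooctadecanoate F1. Noyori hydrogenation (RuCl2[(R)-BINAP], H2, EtOH) should give ethyl (R)-3-hydroxyoctadecanoate F2. Silylation (TBSCl, imidazole, DMF) gives ethyl (R)-3-(tert-butyldimethylsilyloxy)octadecanoate F3, and LiOH in THF/H2O gives (R)-3-(tert-butyldimethylsilyloxy)octadecanoic acid F4. Coupling of F4 with cyclohexane-1,3-dione by DCC/DMAP in CH2Cl2 (O-acylation, then DMAP-mediated O-to-C acyl shift) gives 3-hydroxy-2-[(3R)-3-(tert-butyldimethylsilyloxy)octadecanoyl]cyclohex-2-en-1-one F5. Aqueous HF in MeCN, then TFA in CH2Cl2, removes the silyl group and cyclodehydrates by way of 6, and the route is rejoined at 7.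

2. Step 5. The hydrogen-bonded, acyl-deactivated phenol may resist hydrogen abstraction by the nitroxyl radical, or the acylquinone may add water before it is reduced. The fallback sets out from 9 and avoids the quinone. Elbs persulfate oxidation (K2S2O8, aqueous KOH, pyridine, 0–10 °C), which is known for 2-acyl-3-alkoxyphenols, should give potassium (R)-5-hydroxy-4-oxo-2-pentadecylchroman-8-yl sulfate F6. Hydrolysis of F6 in dilute HCl at 50 °C rejoins the route at 11, so step 6 is not needed. In base the phenolate makes the C4 carbonyl a vinylogous carboxylate, which should suppress C3 enolization and ring opening; the enantiomeric purity would still be checked.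

3. Step 4. Ionic bromination at C3 through the C4 enol, followed by loss of HBr, would give the chromone and destroy C2, and the phenol may be ring-brominated if brominating agent is still present when it forms. The fallback sets out from 7 and comes back at 9. Catalytic dehydrogenation over Pd/C (10 wt %) in refluxing mesitylene under an argon sweep is driven by aromatization of ring A and should leave C2–C3 alone. It makes no compound outside the list (F0).

**Further compounds**

F1 | step 3 | ethyl 3-oxooctadecanoate | CCCCCCCCCCCCCCCC(=O)CC(=O)OCC
F2 | step 3 | ethyl (R)-3-hydroxyoctadecanoate | CCCCCCCCCCCCCCC[C@@H](O)CC(=O)OCC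
F3 | step 3 | ethyl (R)-3-(tert-butyldimethylsilyloxy)octadecanoate | CCCCCCCCCCCCCCC[C@@H](O[Si](C)(C)C(C)(C)C)CC(=O)OCC
F4 | step 3 | (R)-3-(tert-butyldimethylsilyloxy)octadecanoic acid | CCCCCCCCCCCCCCC[C@@H](O[Si](C)(C)C(C)(C)C)CC(=O)O
F5 | step 3 | 3-hydroxy-2-[(3R)-3-(tert-butyldimethylsilyloxy)octadecanoyl]cyclohex-2-en-1-one | CCCCCCCCCCCCCCC[C@@H](O[Si](C)(C)C(C)(C)C)CC(=O)C1=C(O)CCCC1=O
F0 | step 4 | none | none
F6 | step 5 | potassium (R)-5-hydroxy-4-oxo-2-pentadecylchroman-8-yl sulfate | CCCCCCCCCCCCCCC[C@@H]1CC(=O)c2c(O)ccc(OS(=O)(=O)[O-])c2O1.[K+]
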